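**Compound numbering used throughout:** 1–4 enyne branch, 5–19 diyne branch, 20 cycloadduct, 21 boronic acid, 22 target. Benzofuran numbering is O1, C2, C3, C3a, C4–C7, C7a. Ring A is the benzo ring, ring B the 2,4-dioxygenated aryl at C2, ring C the 3,5-dioxygenated aryl at C3.

## The problem

Compound 22 is a trans-2,3-diaryl-2,3-dihydrobenzofuran. Ring A is a resorcinol whose two oxygens (O1 at C7a, OH at C4) flank the carbon C3a that carries C3, and its C6 bears an (E)-4-hydroxystyryl group. A synthesis has to join a five-membered oxygen heterocycle to a 1,2,3,5-tetrasubstituted arene, put the stilbene at C6 and not at C5, and set two adjacent benzylic stereocentres as (2S,3S). C3 is an all-carbon benzylic centre and holds its configuration. C2 is a benzylic ether carbon next to the ortho,para-dioxygenated ring B, so it can ionise and settle into the more stable trans arrangement; C3 can therefore control C2, but not the reverse, and the absolute configuration has to enter at or before C3. The six phenols, the stilbene and the acid-labile O1–C2 bond rule out hydrogenolysis, strong electrophiles and hot protic acid in the endgame. The feature that opens the route is that the six carbons of ring A pair as three former alkynes, C3a–C4, C7a–C7 and C5–C6. The first two pairs are already linked through C3, C2 and O1, which is a 1,6-diyne with an ynol ether at one end, and the third pair can carry the styryl group as a conjugated enyne.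

## Retrosynthesis

**22 to 20.** The last operation should only unmask heteroatoms. The C4 hydroxyl is traced to a C4 trimethylsilyl group and the other five phenols to methyl ethers, which gives 20. One electrophilic boron halide can exchange silicon for boron at C4 (boronic acid 21 after hydrolysis) and cleave the ethers, and peroxide then turns C–B into C–O. An oxygen substituent on that alkyne terminus is not available for the ring-forming step, whereas silicon is, and silicon also steers the regiochemistry there. The forward step must substitute at C4 without loss of silicon to a proton and must leave the stilbene and the O1–C2 bond intact.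

**20 to 19 and 4.** Ring A is cut at C3a–C7a, C4–C5 and C6–C7, a retro-[2+2+2] that opens ring A and the dihydrofuran together and gives diyne 19 and enyne 4. Cuts through C2–C3 or O1–C2 keep ring A as a building block and must then solve its substitution pattern by aromatic substitution between two oxygens. The chosen cut makes that pattern a consequence of how three alkynes are joined and leaves both stereocentres in an acyclic tether. Two rings and three C–C bonds are removed in one step. The forward reaction must spare the ynol ether (neutral catalyst, room temperature), insert the monoalkyne with its substituent next to C7, and leave the alkene of 4 alone.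

**4 to 2 to 1.** The terminal alkyne carbon of 4 is removed, leading through dibromodiene 2 (and acetylide 3) to aldehyde 1, which already holds the E alkene. The two-stage dibromoolefination and elimination is preferred over one-pot diazophosphonate homologation, which is unreliable for enals in methanol.

**19 to 16 to 12 and 13.** The ynol ether is cut at its O–C(sp) bond. Diyne 19 comes from dichlorovinyl ether 16 by elimination and halogen–lithium exchange (17, 18), and 16 from alcohol 12 and 13 (through 14 and 15). This brings in C7a and C7 on oxygen without touching the C2–O bond, so C2 keeps the configuration of the alcohol. The forward steps are strongly basic and must be short and cold because of the silylalkyne and the benzylic, propargylic C3–H.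

**12 to 9 and 10.** The C2–C3 bond is cut into aldehyde 10 and allenylzinc 11, made from mesylate 9. Opening a stilbene oxide with an acetylide would be the neighbouring choice, but ring B would direct attack to C2, the wrong carbon. Here C3 is the nucleophile and C2 the electrophile, and one propargylic stereocentre is translated into both centres: C3 by stereospecific anti SN2′ and syn SE2′ events, C2 by the anti preference of the cyclic transition state.

**9 to 8 to 7 to 5 and 6.** Mesylate 9 comes from alcohol 8, 8 from ynone 7 by reagent-controlled reduction, and 7 from acid chloride 5 and alkyne 6. A ketone reduction is chosen over an enantioselective alkynylation because the facial preference of the pinene-derived borane for alkynyl ketones is well established. Alkyne 6 supplies C3a, C4 and the silicon.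

## Roads not taken

**Alternative 1:** Ring A could be grown around C3 by a Danheiser benzannulation. The cut removes C4–C3a and C7–C7a and leads to cyclobutenone A1 and chiral siloxyalkyne A2. Heating them would give resorcinol monosilyl ether A3 by ring opening of A1, [2+2] addition, a second ring opening and 6π closure.
- Merits: the reaction class is established for siloxyalkynes, the regiochemistry is fixed by the mechanism, no metal is needed, and both ring A oxygens arrive at the right oxidation level. In precedent and in oxygenation this road is better than the chosen one.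
- Weak points: the dihydrofuran is not formed, so O1–C2 must be closed later at the ionisable C2. A2 needs both stereocentres set beforehand and an ester-to-ynolate homologation next to an acidic benzylic C–H. A1 needs its own preparation. The sequence would be several steps longer.
- Comparison: the chosen plan sets against the better precedent the closure of both rings and the attachment of the stilbene in one atom-economic step.

**Alternative 2:** The C2–C3 bond could be made by C–H insertion of a donor/donor carbene. Diazo compound A4 has two equivalent 2,4-dimethoxybenzyl ethers on ring A. With a chiral dirhodium tetracarboxylate it would lose nitrogen and insert into a benzylic C–H of one ether, giving cis-dihydrobenzofuran A5 with C3 as in 22 and C2 epimeric.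
- Merits: the absolute configuration comes from a catalyst in a reaction type shown on closely related diaryl dihydrobenzofurans, the desymmetrisation is elegant, and the C4 oxygen is present from the start. In stereocontrol this road is stronger than the chosen plan, which relies on a stoichiometric chiral borane and on chirality transfer.
- Weak points: C2 must be epimerised with acid. The stilbene is absent and has to be added by activating the C6 oxygen and cross-coupling. The remaining benzyl ether must be removed. A4 requires oxidation of the hydrazone of a doubly ortho-substituted, electron-rich benzophenone.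
- Comparison: the chosen plan answers with convergence, since ring A, the dihydrofuran and the stilbene arrive together and trans directly.

**Alternative 3:** C2–C3 and O1–C2 could be formed in a [4+1] annulation. Base would turn sulfone A6 into ortho-quinone methide A7 and sulfonium salt A8, as the enantiomer that gives (2S,3S)-A9, into its benzylide. Addition of the ylide carbon to the methide carbon and displacement of the sulfide by the phenoxide would give A9, the hexamethyl ether of 22, as the trans isomer.
- Merits: it is the most convergent road, with the whole skeleton and all oxygens in place and trans selectivity inherent. On step count it beats the chosen plan.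
- Weak points: enantiocontrol would rest on a semi-stabilised benzylide from a chiral sulfide, an extrapolation from the carbonyl-stabilised ylides for which asymmetric versions are best developed, and ring B makes A8 prone to ionise. A7 is hindered by the methoxy group next to the methide carbon. A6 needs a substituent introduced between two oxygens of a resorcinol ether. The final demethylation meets the same O1–C2 lability, with one more ether to cleave.
- Comparison: the chosen plan sets against the shorter sequence a stereochemical course that follows from stereospecific steps and a ring A pattern fixed by construction.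

Key step: step 9

Assumption: in the reduction of 7 the silylalkynyl group is taken to act as the small substituent and the aryl group as the large one, as in other alkynyl ketone reductions with this borane.

## Route

Step 1
Reactants: 1 4-methoxycinnamaldehyde, (E)-3-(4-methoxyphenyl)prop-2-enal
Product: 2 1-[(1E)-4,4-dibromobuta-1,3-dien-1-yl]-4-methoxybenzene
Conditions: CBr4 (2 equiv), PPh3 (4 equiv), CH2Cl2, 0 °C
Reagents that add atoms: carbon tetrabromide, BrC(Br)(Br)Br
Why: First stage of the Corey–Fuchs homologation: the dibromomethylene ylide formed from PPh3 and CBr4 olefinates the aldehyde in a Wittig reaction, and the E alkene of the enal takes no part and should be retained.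

Step 2
Reactants: 2 1-[(1E)-4,4-dibromobuta-1,3-dien-1-yl]-4-methoxybenzene
Product: 4 1-[(1E)-but-1-en-3-yn-1-yl]-4-methoxybenzene, via lithium enynide 3 (not isolated)
Conditions: n-BuLi (2.2 equiv), THF, −78 °C; then H2O, −78 to 0 °C
Reagents that add atoms: n-butyllithium, [Li]CCCC (lithium of 3 only)
Why: Second stage of the Corey–Fuchs reaction: bromine–lithium exchange, Fritsch–Buttenberg–Wiechell 1,2-shift and deprotonation give acetylide 3, which water protonates; the styrene double bond is inert at −78 °C and should keep its E geometry, and 4 is stored cold in solution and used soon.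

Step 3
Reactants: 5 3,5-dimethoxybenzoyl chloride; 6 ethynyltrimethylsilane
Product: 7 1-(3,5-dimethoxyphenyl)-3-(trimethylsilyl)prop-2-yn-1-one
Conditions: PdCl2(PPh3)2 (2 mol%), CuI (4 mol%), Et3N (1.2 equiv), THF, 20 °C
Reagents that add atoms: none
Why: Acyl Sonogashira coupling: oxidative addition of the aroyl chloride to zerovalent palladium, transmetalation of the copper acetylide and reductive elimination give the silyl ynone; with about one equivalent of amine at room temperature neither desilylation nor conjugate addition should compete.

Step 4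
Reactants: 7 1-(3,5-dimethoxyphenyl)-3-(trimethylsilyl)prop-2-yn-1-one
Product: 8 (1R)-1-(3,5-dimethoxyphenyl)-3-(trimethylsilyl)prop-2-yn-1-ol
Conditions: (R)-Alpine-Borane (B-isopinocampheyl-9-BBN from (+)-α-pinene, 1.5 equiv), neat, 20 °C; then HOCH2CH2NH2, Et2O, 0 °C
Reagents that add atoms: none
Why: Midland reduction of an alkynyl ketone: the pinanyl C–H hydride is delivered in a boat-like six-membered transition state in which the rod-shaped silylalkynyl group sits next to the pinane methyl and the aryl group points away, which with the borane from (+)-α-pinene should set the carbinol centre as R; ethanolamine releases 8 without the basic peroxide that could cleave the C–Si bond.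

Step 5
Reactants: 8 (1R)-1-(3,5-dimethoxyphenyl)-3-(trimethylsilyl)prop-2-yn-1-ol
Product: 9 (1R)-1-(3,5-dimethoxyphenyl)-3-(trimethylsilyl)prop-2-yn-1-yl methanesulfonate
Conditions: MsCl (1.2 equiv), Et3N (1.5 equiv), CH2Cl2, −78 °C; cold aqueous work-up, used at once without chromatography
Reagents that add atoms: methanesulfonyl chloride, CS(=O)(=O)Cl
Why: O-Sulfonylation (mesylation) breaks no bond to the stereocentre, so the R configuration is kept; the two meta methoxy groups do not stabilise a benzylic cation, which should make this secondary propargylic mesylate manageable at low temperature.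

Step 6
Reactants: 9 (1R)-1-(3,5-dimethoxyphenyl)-3-(trimethylsilyl)prop-2-yn-1-yl methanesulfonate; 10 2,4-dimethoxybenzaldehyde
Product: 12 (1S,2S)-1-(2,4-dimethoxyphenyl)-2-(3,5-dimethoxyphenyl)-4-(trimethylsilyl)but-3-yn-1-ol, via allenylzinc 11 (not isolated)
Conditions: Pd(OAc)2 (5 mol%), PPh3 (5 mol%), Et2Zn (3 equiv), 10 (1.2 equiv), THF, −78 to −20 °C; then aq. NH4Cl
Reagents that add atoms: diethylzinc, CC[Zn]CC (ethylzinc group of 11 only)
Why: Marshall propargylation: zerovalent palladium displaces the mesylate in an anti SN2′ sense, transmetalation with retention gives the axially chiral allenylzinc 11, and 11 adds to the aldehyde through a cyclic SE2′ transition state on the face that carries zinc, so the new C–C bond replaces the C–O bond with inversion (R in 9 becomes S at C2 of 12); in that transition state the aldehyde aryl group turns away from the aryl group on the allene terminus, which should give the anti isomer (S at C1).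

Step 7
Reactants: 12 (1S,2S)-1-(2,4-dimethoxyphenyl)-2-(3,5-dimethoxyphenyl)-4-(trimethylsilyl)but-3-yn-1-ol; 13 trichloroethylene
Product: 16 [(3S,4S)-4-{[(E)-1,2-dichloroethenyl]oxy}-4-(2,4-dimethoxyphenyl)-3-(3,5-dimethoxyphenyl)but-1-yn-1-yl]trimethylsilane, via potassium alkoxide 14 (not isolated), via dichloroacetylene 15 (not isolated)
Conditions: KH (1.3 equiv), THF, 0 °C; then 13 (1.2 equiv), −50 to 20 °C
Reagents that add atoms: potassium hydride, [K+].[H-] (potassium of 14 only)
Why: Dichlorovinyl ether formation by the trichloroethylene route to ynol ethers: base converts 13 into dichloroacetylene 15, alkoxide 14 adds to it in an anti fashion and the vinyl anion is protonated by further 13, which gives the E enol ether; only the O–H bond of 12 reacts, so both stereocentres are untouched.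

Step 8
Reactants: 16 [(3S,4S)-4-{[(E)-1,2-dichloroethenyl]oxy}-4-(2,4-dimethoxyphenyl)-3-(3,5-dimethoxyphenyl)but-1-yn-1-yl]trimethylsilane
Product: 19 [(3S,4S)-4-(2,4-dimethoxyphenyl)-3-(3,5-dimethoxyphenyl)-4-(ethynyloxy)but-1-yn-1-yl]trimethylsilane, via chloroalkynyl ether 17 (not isolated), via lithium alkynyl ether 18 (not isolated)
Conditions: n-BuLi (2.4 equiv), THF, −78 to −40 °C; then MeOH, −78 °C; cold neutral work-up, used directly
Reagents that add atoms: n-butyllithium, [Li]CCCC (lithium of 18 only)
Why: Ynol ether synthesis from a 1,2-dichlorovinyl ether: deprotonation of the vinyl C–H and loss of chloride give chloroalkyne 17, chlorine–lithium exchange gives 18, and methanol protonates it; both events should be much faster at −78 °C than attack on silicon or removal of the C3–H, and 19 is kept at or below room temperature because benzylic ynol ethers rearrange on heating.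

Step 9
Reactants: 19 [(3S,4S)-4-(2,4-dimethoxyphenyl)-3-(3,5-dimethoxyphenyl)-4-(ethynyloxy)but-1-yn-1-yl]trimethylsilane; 4 1-[(1E)-but-1-en-3-yn-1-yl]-4-methoxybenzene
Product: 20 [(2S,3S)-2-(2,4-dimethoxyphenyl)-3-(3,5-dimethoxyphenyl)-6-[(E)-2-(4-methoxyphenyl)ethenyl]-2,3-dihydro-1-benzofuran-4-yl]trimethylsilane
Conditions: Cp*RuCl(cod) (10 mol%), 4 (3 equiv), ClCH2CH2Cl, 20 °C, 19 added over 2 h
Reagents that add atoms: none
Why: Proposed new method: a 1,6-diyne whose tether contains the oxygen of an ynol ether has not been used in a [2+2+2] cyclotrimerization, but the reaction should follow the accepted course of Cp*RuCl catalysis, in which the two alkyne arms of 19 couple oxidatively on ruthenium to a bicyclic ruthenacycle, the alkyne of 4 inserts and reductive elimination releases the arene; the closest known reaction type is the ruthenium- or rhodium-catalysed cyclotrimerization of oxygen- and nitrogen-tethered 1,6-diynes, ynamide-containing ones included, with terminal alkynes to give fused benzenes such as indolines. The dihydrofuran ring closes in the oxidative coupling, which forms C3a–C7a and fuses a five-membered ring to the metallacycle; ring A closes when C4–C5 and C6–C7 form by insertion and reductive elimination, a formal [2+2+2] cycloaddition. No stereocentre is created: C2 and C3 lie in the tether, no bond to them is made or broken by the neutral catalyst, and the trans relationship of 20 is the anti relationship of 12. The selectivity the step needs is regiochemical, styryl at C6 and not at C5, and the trimethylsilyl group secures it: it makes the C4 end of the metallacycle the hindered one, so the substituted carbon of 4 should bond to the unsubstituted C7 end, the meta orientation that unsymmetrical 1,6-diynes show with this catalyst. The alkyne of 4 should react in preference to its 1,2-disubstituted alkene because alkynes insert into the ruthenacycle far faster. An excess of 4 and slow addition of 19 are meant to suppress self-coupling of the diyne, and room temperature keeps 19 below the range in which benzylic ynol ethers decompose by sigmatropic or retro-ene pathways.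

Step 10
Reactants: 20 [(2S,3S)-2-(2,4-dimethoxyphenyl)-3-(3,5-dimethoxyphenyl)-6-[(E)-2-(4-methoxyphenyl)ethenyl]-2,3-dihydro-1-benzofuran-4-yl]trimethylsilane
Product: 22 4-[(2S,3S)-3-(3,5-dihydroxyphenyl)-4-hydroxy-6-[(E)-2-(4-hydroxyphenyl)ethenyl]-2,3-dihydro-1-benzofuran-2-yl]benzene-1,3-diol, via boronic acid 21 (not isolated)
Conditions: BBr3 (10 equiv), CH2Cl2, −78 to 20 °C; MeOH then H2O, 0 °C; then 30% aq. H2O2, NaHCO3, THF–H2O, 0 °C
Reagents that add atoms: boron tribromide, BrB(Br)Br (boron of 21 only); water, O (boron-bound hydroxyls of 21 only); hydrogen peroxide, OO (C4 oxygen of 22)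
Why: Electrophilic ipso-borodesilylation (boron attacks C4 and the β-silyl cation loses the silyl group) runs alongside the usual BBr3 cleavage of the five aryl methyl ethers, hydrolysis gives boronic acid 21, and peroxide oxidises its C–B bond with 1,2-shift of the aryl group from boron to oxygen, which places the hydroxyl exactly at C4. C3 is not involved, and because the trans isomer is the more stable one, reversible opening of the O1–C2 bond under the Lewis acid should not erode the configuration at C2.

## Compound list

1 | 4-methoxycinnamaldehyde, (E)-3-(4-methoxyphenyl)prop-2-enal | COc1ccc(/C=C/C=O)cc1 | starting material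
2 | 1-[(1E)-4,4-dibromobuta-1,3-dien-1-yl]-4-methoxybenzene | COc1ccc(/C=C/C=C(Br)Br)cc1 | intermediate
3 | [(3E)-4-(4-methoxyphenyl)but-3-en-1-yn-1-yl]lithium (not isolated) | [Li]C#C/C=C/c1ccc(OC)cc1 | intermediate
4 | 1-[(1E)-but-1-en-3-yn-1-yl]-4-methoxybenzene | C#C/C=C/c1ccc(OC)cc1 | intermediate
5 | 3,5-dimethoxybenzoyl chloride | COc1cc(OC)cc(C(=O)Cl)c1 | starting material
6 | ethynyltrimethylsilane | C#C[Si](C)(C)C | starting material
7 | 1-(3,5-dimethoxyphenyl)-3-(trimethylsilyl)prop-2-yn-1-one | COc1cc(OC)cc(C(=O)C#C[Si](C)(C)C)c1 | intermediate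
8 | (1R)-1-(3,5-dimethoxyphenyl)-3-(trimethylsilyl)prop-2-yn-1-ol | O[C@@H](C#C[Si](C)(C)C)c1cc(OC)cc(OC)c1 | intermediate
9 | (1R)-1-(3,5-dimethoxyphenyl)-3-(trimethylsilyl)prop-2-yn-1-yl methanesulfonate | CS(=O)(=O)O[C@@H](C#C[Si](C)(C)C)c1cc(OC)cc(OC)c1 | intermediate
10 | 2,4-dimethoxybenzaldehyde | COc1ccc(C=O)c(OC)c1 | starting material
11 | [(aS)-3-(3,5-dimethoxyphenyl)-1-(trimethylsilyl)propa-1,2-dien-1-yl](ethyl)zinc (not isolated) | [H]C(c1cc(OC)cc(OC)c1)=[C@]=C([Si](C)(C)C)[Zn]CC | intermediate
12 | (1S,2S)-1-(2,4-dimethoxyphenyl)-2-(3,5-dimethoxyphenyl)-4-(trimethylsilyl)but-3-yn-1-ol | O[C@H](c1ccc(OC)cc1OC)[C@H](C#C[Si](C)(C)C)c1cc(OC)cc(OC)c1 | intermediate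
13 | trichloroethylene | ClC=C(Cl)Cl | starting material
14 | potassium (1S,2S)-1-(2,4-dimethoxyphenyl)-2-(3,5-dimethoxyphenyl)-4-(trimethylsilyl)but-3-yn-1-olate (not isolated) | [K+].[O-][C@H](c1ccc(OC)cc1OC)[C@H](C#C[Si](C)(C)C)c1cc(OC)cc(OC)c1 | intermediate
15 | dichloroacetylene (not isolated) | ClC#CCl | intermediate
16 | [(3S,4S)-4-{[(E)-1,2-dichloroethenyl]oxy}-4-(2,4-dimethoxyphenyl)-3-(3,5-dimethoxyphenyl)but-1-yn-1-yl]trimethylsilane | Cl/C=C(Cl)\O[C@H](c1ccc(OC)cc1OC)[C@H](C#C[Si](C)(C)C)c1cc(OC)cc(OC)c1 | intermediate
17 | [(3S,4S)-4-[(chloroethynyl)oxy]-4-(2,4-dimethoxyphenyl)-3-(3,5-dimethoxyphenyl)but-1-yn-1-yl]trimethylsilane (not isolated) | ClC#CO[C@H](c1ccc(OC)cc1OC)[C@H](C#C[Si](C)(C)C)c1cc(OC)cc(OC)c1 | intermediate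
18 | ({[(1S,2S)-1-(2,4-dimethoxyphenyl)-2-(3,5-dimethoxyphenyl)-4-(trimethylsilyl)but-3-yn-1-yl]oxy}ethynyl)lithium (not isolated) | [Li]C#CO[C@H](c1ccc(OC)cc1OC)[C@H](C#C[Si](C)(C)C)c1cc(OC)cc(OC)c1 | intermediate
19 | [(3S,4S)-4-(2,4-dimethoxyphenyl)-3-(3,5-dimethoxyphenyl)-4-(ethynyloxy)but-1-yn-1-yl]trimethylsilane | C#CO[C@H](c1ccc(OC)cc1OC)[C@H](C#C[Si](C)(C)C)c1cc(OC)cc(OC)c1 | intermediate
20 | [(2S,3S)-2-(2,4-dimethoxyphenyl)-3-(3,5-dimethoxyphenyl)-6-[(E)-2-(4-methoxyphenyl)ethenyl]-2,3-dihydro-1-benzofuran-4-yl]trimethylsilane | COc1ccc(/C=C/c2cc([Si](C)(C)C)c3c(c2)O[C@H](c2ccc(OC)cc2OC)[C@H]3c2cc(OC)cc(OC)c2)cc1 | intermediate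
21 | [(2S,3S)-2-(2,4-dihydroxyphenyl)-3-(3,5-dihydroxyphenyl)-6-[(E)-2-(4-hydroxyphenyl)ethenyl]-2,3-dihydro-1-benzofuran-4-yl]boronic acid (not isolated) | Oc1ccc(/C=C/c2cc(B(O)O)c3c(c2)O[C@H](c2ccc(O)cc2O)[C@H]3c2cc(O)cc(O)c2)cc1 | intermediate
22 | 4-[(2S,3S)-3-(3,5-dihydroxyphenyl)-4-hydroxy-6-[(E)-2-(4-hydroxyphenyl)ethenyl]-2,3-dihydro-1-benzofuran-2-yl]benzene-1,3-diol | Oc1ccc(/C=C/c2cc(O)c3c(c2)O[C@H](c2ccc(O)cc2O)[C@H]3c2cc(O)cc(O)c2)cc1 | target

## Step count and risks

Total: 10 steps. Longest linear sequence: 8 steps (steps 3 to 10, from 5 to 22).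

**Step 9 (key step, proposed new method).** Three things can go wrong. The electron-rich ynol ether arm may decompose, or bind the metal unproductively, before oxidative coupling. The silyl-bearing arm slows that coupling, so self-trimerization of the enyne may outrun co-cyclization. Insertion may also take the wrong orientation and put the styryl group at C5. The fallback uses known reaction types and runs from 12 back to 20. Alcohol 12 would be silylated with chloro(ethynyl)dimethylsilane and imidazole to the ethynyl(dimethyl)silyl ether F1. This silyl-ether-tethered diyne would be cyclotrimerized with 4 under RhCl(PPh3)3 in toluene at 60–80 °C, a temporary silicon-tether cyclotrimerization, to the benzo-fused oxasiline F2, whose aryl–silicon bond marks the position of O1. Tamao oxidation (H2O2, KF, KHCO3, THF–MeOH) of that alkoxysilane, to which the aryl–SiMe3 group at C4 is inert, would give the phenol alcohol F3. Acid-catalysed cyclodehydration (camphorsulfonic acid, CH2Cl2, 0 °C) through the ring-B-stabilised benzylic cation would then close O1–C2 under thermodynamic control to the trans isomer 20.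

**Step 7.** The potassium alkoxide may fragment by retro-propargylation, since the leaving carbanion is stabilised by aryl and silylalkynyl groups. Base may also isomerise the propargylic C3–H towards an allene, and silicon may transfer from the alkyne to an alkoxide oxygen. The fallback avoids a free alkoxide and runs from 12 to 19. Alcohol 12 would be formylated with acetic formic anhydride and pyridine to the formate F4. The formate carbonyl would be converted with PPh3 and CBr4 into the 2,2-dibromovinyl ether F5. Treating F5 with n-BuLi at −78 °C and then methanol would give 18 and from it 19.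

**Step 6.** The benzylic propargylic mesylate may ionise before oxidative addition, and the aryl-substituted allenylmetal may racemise by propargyl–allenyl exchange; both processes erode enantiomeric purity. Anti selectivity towards an aromatic aldehyde may also be modest. The fallback runs from 8 to 12 through an isolable, configurationally stable allenylboron reagent. Alcohol 8 would be converted with methyl chloroformate and pyridine into the methyl carbonate F6. Copper-catalysed anti SN2′ borylation (CuCl, NaOt-Bu, Xantphos, bis(pinacolato)diboron, THF) would give the (aR)-allenylboronate F7. Warming F7 with 10 should give 12 after work-up, through a closed six-membered transition state with the same syn SE2′ course.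

**Step 10.** Heterolysis of the O1–C2 bond under the Lewis acid may be followed by elimination or Friedel–Crafts capture instead of reclosure. Protodesilylation may compete with borodesilylation if hydrogen bromide is present, and the free polyphenol may be oxidised by peroxide. The fallback separates the events and runs from 20 to 22. BCl3 in CH2Cl2 at −78 to 0 °C, followed by pinacol and Et3N, would give the pinacol boronate F8 with the methyl ethers intact. NaBO3 in THF–H2O would give the C4 phenol F9. The five methyl ethers would then be removed with BCl3 and n-Bu4NI at −78 to 0 °C to give 22.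

Further compounds
F1 | step 9 | [(3S,4S)-4-(2,4-dimethoxyphenyl)-3-(3,5-dimethoxyphenyl)-4-{[ethynyl(dimethyl)silyl]oxy}but-1-yn-1-yl]trimethylsilane | C#C[Si](C)(C)O[C@H](c1ccc(OC)cc1OC)[C@H](C#C[Si](C)(C)C)c1cc(OC)cc(OC)c1
F2 | step 9 | (3S,4S)-3-(2,4-dimethoxyphenyl)-4-(3,5-dimethoxyphenyl)-7-[(E)-2-(4-methoxyphenyl)ethenyl]-1,1-dimethyl-5-(trimethylsilyl)-3,4-dihydro-1H-2,1-benzoxasiline | C[Si]1(C)O[C@H](c2ccc(OC)cc2OC)[C@@H](c2cc(OC)cc(OC)c2)c2c([Si](C)(C)C)cc(/C=C/c3ccc(OC)cc3)cc12
F3 | step 9 | 2-[(1S,2S)-2-(2,4-dimethoxyphenyl)-1-(3,5-dimethoxyphenyl)-2-hydroxyethyl]-5-[(E)-2-(4-methoxyphenyl)ethenyl]-3-(trimethylsilyl)phenol | O[C@H](c1ccc(OC)cc1OC)[C@@H](c1cc(OC)cc(OC)c1)c1c(O)cc(/C=C/c2ccc(OC)cc2)cc1[Si](C)(C)C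
F4 | step 7 | (1S,2S)-1-(2,4-dimethoxyphenyl)-2-(3,5-dimethoxyphenyl)-4-(trimethylsilyl)but-3-yn-1-yl formate | O=CO[C@H](c1ccc(OC)cc1OC)[C@H](C#C[Si](C)(C)C)c1cc(OC)cc(OC)c1
F5 | step 7 | [(3S,4S)-4-[(2,2-dibromoethenyl)oxy]-4-(2,4-dimethoxyphenyl)-3-(3,5-dimethoxyphenyl)but-1-yn-1-yl]trimethylsilane | BrC(Br)=CO[C@H](c1ccc(OC)cc1OC)[C@H](C#C[Si](C)(C)C)c1cc(OC)cc(OC)c1
F6 | step 6 | (1R)-1-(3,5-dimethoxyphenyl)-3-(trimethylsilyl)prop-2-yn-1-yl methyl carbonate | COC(=O)O[C@@H](C#C[Si](C)(C)C)c1cc(OC)cc(OC)c1
F7 | step 6 | 2-[(aR)-3-(3,5-dimethoxyphenyl)-1-(trimethylsilyl)propa-1,2-dien-1-yl]-4,4,5,5-tetramethyl-1,3,2-dioxaborolane | [H]C(c1cc(OC)cc(OC)c1)=[C@]=C([Si](C)(C)C)B1OC(C)(C)C(C)(C)O1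
F8 | step 10 | 2-[(2S,3S)-2-(2,4-dimethoxyphenyl)-3-(3,5-dimethoxyphenyl)-6-[(E)-2-(4-methoxyphenyl)ethenyl]-2,3-dihydro-1-benzofuran-4-yl]-4,4,5,5-tetramethyl-1,3,2-dioxaborolane | COc1ccc(/C=C/c2cc(B3OC(C)(C)C(C)(C)O3)c3c(c2)O[C@H](c2ccc(OC)cc2OC)[C@H]3c2cc(OC)cc(OC)c2)cc1
F9 | step 10 | (2S,3S)-2-(2,4-dimethoxyphenyl)-3-(3,5-dimethoxyphenyl)-6-[(E)-2-(4-methoxyphenyl)ethenyl]-2,3-dihydro-1-benzofuran-4-ol | COc1ccc(/C=C/c2cc(O)c3c(c2)O[C@H](c2ccc(OC)cc2OC)[C@H]3c2cc(OC)cc(OC)c2)cc1
A1 | alternative 1 | 3-[(E)-2-(4-methoxyphenyl)ethenyl]cyclobut-2-en-1-one | COc1ccc(/C=C/C2=CC(=O)C2)cc1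
A2 | alternative 1 | tert-butyl{[(1S,2S)-1-(2,4-dimethoxyphenyl)-2-(3,5-dimethoxyphenyl)-4-{[tri(propan-2-yl)silyl]oxy}but-3-yn-1-yl]oxy}dimethylsilane | CC(C)(C)[Si](C)(C)O[C@H](c1ccc(OC)cc1OC)[C@H](C#CO[Si](C(C)C)(C(C)C)C(C)C)c1cc(OC)cc(OC)c1
A3 | alternative 1 | 2-[(1S,2S)-2-[(tert-butyldimethylsilyl)oxy]-2-(2,4-dimethoxyphenyl)-1-(3,5-dimethoxyphenyl)ethyl]-5-[(E)-2-(4-methoxyphenyl)ethenyl]-3-{[tri(propan-2-yl)silyl]oxy}phenol | CC(C)(C)[Si](C)(C)O[C@H](c1ccc(OC)cc1OC)[C@H](c1c(O)cc(/C=C/c2ccc(OC)cc2)cc1O[Si](C(C)C)(C(C)C)C(C)C)c1cc(OC)cc(OC)c1
A4 | alternative 2 | {4-[diazo(3,5-dimethoxyphenyl)methyl]-3,5-bis[(2,4-dimethoxybenzyl)oxy]phenoxy}tri(propan-2-yl)silane | [N-]=[N+]=C(c1cc(OC)cc(OC)c1)c1c(OCc2ccc(OC)cc2OC)cc(O[Si](C(C)C)(C(C)C)C(C)C)cc1OCc1ccc(OC)cc1OC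
A5 | alternative 2 | {[(2R,3S)-4-[(2,4-dimethoxybenzyl)oxy]-2-(2,4-dimethoxyphenyl)-3-(3,5-dimethoxyphenyl)-2,3-dihydro-1-benzofuran-6-yl]oxy}tri(propan-2-yl)silane | CC(C)[Si](C(C)C)(C(C)C)Oc1cc(OCc2ccc(OC)cc2OC)c2c(c1)O[C@@H](c1ccc(OC)cc1OC)[C@H]2c1cc(OC)cc(OC)c1
A6 | alternative 3 | 2-[(3,5-dimethoxyphenyl)(4-methylbenzenesulfonyl)methyl]-3-methoxy-5-[(E)-2-(4-methoxyphenyl)ethenyl]phenol (racemic) | COc1ccc(/C=C/c2cc(O)c(C(c3cc(OC)cc(OC)c3)S(=O)(=O)c3ccc(C)cc3)c(OC)c2)cc1
A7 | alternative 3 | 6-[(3,5-dimethoxyphenyl)methylidene]-5-methoxy-3-[(E)-2-(4-methoxyphenyl)ethenyl]cyclohexa-2,4-dien-1-one | COc1ccc(/C=C/C2=CC(=O)C(=Cc3cc(OC)cc(OC)c3)C(OC)=C2)cc1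
A8 | alternative 3 | 1-(2,4-dimethoxybenzyl)-trans-2,5-dimethylthiolan-1-ium tetrafluoroborate (enantiopure; thiolane stereocentres left unspecified in the SMILES) | COc1ccc(C[S+]2C(C)CCC2C)c(OC)c1.F[B-](F)(F)F
A9 | alternative 3 | (2S,3S)-2-(2,4-dimethoxyphenyl)-3-(3,5-dimethoxyphenyl)-4-methoxy-6-[(E)-2-(4-methoxyphenyl)ethenyl]-2,3-dihydro-1-benzofuran | COc1ccc(/C=C/c2cc(OC)c3c(c2)O[C@H](c2ccc(OC)cc2OC)[C@H]3c2cc(OC)cc(OC)c2)cc1
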